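**Retrosynthetic overview**

1. Target → Claisen–Schmidt disconnection of the enone C(α)=C(β): ring A methyl ketone (2,4-dihydroxyacetophenone, 4-OH masked as a THP acetal) + ring B aldehyde (4-hydroxy-3,5-diprenylbenzaldehyde). The (E) geometry comes from thermodynamic dehydration; the THP group is removed in the same flask.
2. Ring B aldehyde → each ortho C-prenyl group is traced back, through an aromatic Claisen shift, to an aryl–O–C(CH3)2CH=CH2 ether. The key step is the catalytic formation of this aryl C–O bond, twice in one flask, from 4-hydroxybenzaldehyde and 2-methylbut-3-en-2-ol.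
3. Ring A ketone → 2,4-dihydroxyacetophenone + 3,4-dihydro-2H-pyran (C–O acetal).
4. Ring order: no ring is constructed. Rings A and B are bought as intact benzene rings; the only ring added (the oxane of the THP group, step 2) is temporary and leaves in step 3.

Assumption: the target has no stereocentre, so "single enantiomer" is read as the single (E)-alkene isomer of the given SMILES.

**Route**

Step 1
Reactants: 1 4-hydroxybenzaldehyde; 2 2-methylbut-3-en-2-ol (2.6 equiv)
Product: 6 4-hydroxy-3,5-bis(3-methylbut-2-en-1-yl)benzaldehyde, via aryl tert-prenyl ether 3 (not isolated), via monoprenyl phenol 4 (not isolated), via second tert-prenyl ether 5 (not isolated)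
Conditions: Pd2(dba)3 (2.5 mol %), Xantphos (5.5 mol %), mesitylene, sealed tube, 140 °C, 24 h; then vent, Ar sweep, 110 °C, 1 h
Reagents that add atoms: none
Why: Proposed new method: zerovalent palladium/Xantphos ionises the tertiary allylic alcohol 2 (the acidic phenol, pKa about 7.6, is the proton source) to a 1,1-dimethylallylpalladium phenoxide ion pair that closes the aryl C–O bond reversibly at either allyl terminus, and at 140 °C only the tertiary ether 3 leaves this equilibrium, by the fast, irreversible aromatic Claisen [3,3] shift that puts a linear prenyl group on the ortho carbon (4), after which 4 runs the same cycle through 5 (shift to the free ortho carbon, para position blocked by CHO) to 6 and the sequence stops because no ortho hydrogen is left; the closest known reaction types are the dehydrative Tsuji–Trost O-allylation of phenols with allylic alcohols and the stepwise palladium-catalysed 1,1-dimethylallylation of phenols with tertiary allylic carbonates followed by a separate thermal Claisen rearrangement, which have not been merged into one catalytic double ortho-prenylation using the free alcohol; no stereocentre is formed.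

Step 2
Reactants: 7 2,4-dihydroxyacetophenone
Product: 8 1-[2-hydroxy-4-(oxan-2-yloxy)phenyl]ethan-1-one (racemic at the acetal carbon)
Conditions: 3,4-dihydro-2H-pyran (2.5 equiv), PPTS (10 mol %), CH2Cl2, rt, 6 h
Reagents that add atoms: 3,4-dihydro-2H-pyran, C1=COCCC1
Why: Acid-catalysed tetrahydropyranylation (addition of the phenol O–H across the enol ether) is selective for the 4-OH because the 2-OH is held in a hydrogen bond to the ketone; the acetal stereocentre forms racemic, which does not matter since it is removed in step 3.

Step 3
Reactants: 6 4-hydroxy-3,5-bis(3-methylbut-2-en-1-yl)benzaldehyde; 8 1-[2-hydroxy-4-(oxan-2-yloxy)phenyl]ethan-1-one (1.2 equiv)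
Product: 10 abyssinone VI, via THP-protected chalcone 9 (not isolated)
Conditions: KOH (60% aq, 20 equiv), EtOH, 0 °C to rt, 48 h, dark; then THF, 3 M aq HCl to pH 1, rt, 2 h
Reagents that add atoms: none
Why: Claisen–Schmidt condensation, in which the enolate of 8 (4-oxygen masked, so not a vinylogous carboxylate) adds to the aldehyde of 6 and E1cB loss of water gives the thermodynamically favoured (E)-enone, followed by hydrolysis of the aryl THP acetal in dilute acid at room temperature, which is too mild to cyclise the ortho-prenyl phenol to a chroman or the 2'-hydroxychalcone to a flavanone; no stereocentre is formed.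

**Compound list**

1 | 4-hydroxybenzaldehyde | O=Cc1ccc(O)cc1 | starting material
2 | 2-methylbut-3-en-2-ol | CC(C)(O)C=C | starting material
3 | 4-[(2-methylbut-3-en-2-yl)oxy]benzaldehyde | C=CC(C)(C)Oc1ccc(C=O)cc1 | intermediate
4 | 4-hydroxy-3-(3-methylbut-2-en-1-yl)benzaldehyde | CC(C)=CCc1cc(C=O)ccc1O | intermediate
5 | 4-[(2-methylbut-3-en-2-yl)oxy]-3-(3-methylbut-2-en-1-yl)benzaldehyde | C=CC(C)(C)Oc1ccc(C=O)cc1CC=C(C)C | intermediate
6 | 4-hydroxy-3,5-bis(3-methylbut-2-en-1-yl)benzaldehyde | CC(C)=CCc1cc(C=O)cc(CC=C(C)C)c1O | intermediate
7 | 2,4-dihydroxyacetophenone, 1-(2,4-dihydroxyphenyl)ethan-1-one | CC(=O)c1ccc(O)cc1O | starting material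
8 | 1-[2-hydroxy-4-(oxan-2-yloxy)phenyl]ethan-1-one, racemic | CC(=O)c1ccc(OC2CCCCO2)cc1O | intermediate
9 | (E)-1-[2-hydroxy-4-(oxan-2-yloxy)phenyl]-3-[4-hydroxy-3,5-bis(3-methylbut-2-en-1-yl)phenyl]prop-2-en-1-one, racemic at the acetal carbon | CC(C)=CCc1cc(/C=C/C(=O)c2ccc(OC3CCCCO3)cc2O)cc(CC=C(C)C)c1O | intermediate
10 | abyssinone VI, (E)-1-(2,4-dihydroxyphenyl)-3-[4-hydroxy-3,5-bis(3-methylbut-2-en-1-yl)phenyl]prop-2-en-1-one | CC(C)=CCc1cc(/C=C/C(=O)c2ccc(O)cc2O)cc(CC=C(C)C)c1O | target

**Step count**

Total steps: 3. Longest linear sequence: 2 steps (1 → 6 → 10, or 7 → 8 → 10).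

**Steps most likely to fail, with fallbacks**

Step 1 (the proposed new step) is the most likely to fail. The linear O-prenyl ethers may act as a sink and not as a reservoir. The zerovalent palladium catalyst may die at 140 °C before the second cycle is complete. The ortho-prenyl phenols 4 and 6 could close to 2,2-dimethylchromans if the medium turns acidic. The final vent stage is meant to expel surplus donor as isoprene, so that any O-prenyl ether of 6 returns to the free phenol. The fallback uses known chemistry only, sets out from 1 and comes back at 6, and keeps the aryl C–O bond as the key bond. Compound 1 is O-alkylated with 3-chloro-3-methylbut-1-yne (K2CO3, KI, CuI cat., acetone, reflux) to the tertiary propargyl ether 4-[(2-methylbut-3-yn-2-yl)oxy]benzaldehyde F1. Semi-hydrogenation (H2, Pd/CaCO3 poisoned with Pb(OAc)2, quinoline, EtOAc) gives 3, now isolated, and heating (N,N-diethylaniline, 140 °C) gives 4 by aromatic Claisen rearrangement. The same three operations on 4 give 4-[(2-methylbut-3-yn-2-yl)oxy]-3-(3-methylbut-2-en-1-yl)benzaldehyde F2, then 5, then 6. This costs six operations in place of one.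

Step 3 is the next most likely to fail. Under KOH the aldehyde 6 reacts as its phenoxide, a poor electrophile, so conversion may stall. The acid stage in the crude mixture may leave some 9 or start chroman or flavanone formation. The fallback sets out from 6 and comes back at 10. Compound 6 is protected (MOMCl, K2CO3, acetone, rt) as 4-(methoxymethoxy)-3,5-bis(3-methylbut-2-en-1-yl)benzaldehyde F3. This neutral aldehyde is condensed with 8 (KOH, EtOH/H2O, rt, then AcOH) to the doubly protected chalcone (E)-1-[2-hydroxy-4-(oxan-2-yloxy)phenyl]-3-[4-(methoxymethoxy)-3,5-bis(3-methylbut-2-en-1-yl)phenyl]prop-2-en-1-one F4, which is isolated and purified. Both acetals are then removed in a separate, controlled step (3 M HCl, MeOH, 40 °C) to give 10.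

Step 2 is the least risky of the three. Some bis-THP ether may form, and the aryl THP acetal may partly hydrolyse on silica. The fallback drops protection altogether; it sets out from 7 and comes back at 10, using 6 from step 1 and bypassing 8 and 9. Compound 7 is treated in THF at −78 °C with LiN(SiMe3)2 (3.3 equiv, covering both phenols and the methyl ketone). Compound 6, pre-treated with LiN(SiMe3)2 (1.1 equiv), is added, and the mixture is warmed to rt and quenched with aqueous HCl to give 10 directly. Lithium amide-mediated condensation of unprotected hydroxyacetophenones with benzaldehydes in THF is known. It is held in reserve because the phenoxide aldehyde makes the yield less predictable. It makes no compound outside the list (new compounds: none F0).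

**Further compounds**

F1 | step 1 | 4-[(2-methylbut-3-yn-2-yl)oxy]benzaldehyde | C#CC(C)(C)Oc1ccc(C=O)cc1
F2 | step 1 | 4-[(2-methylbut-3-yn-2-yl)oxy]-3-(3-methylbut-2-en-1-yl)benzaldehyde | C#CC(C)(C)Oc1ccc(C=O)cc1CC=C(C)C
F3 | step 3 | 4-(methoxymethoxy)-3,5-bis(3-methylbut-2-en-1-yl)benzaldehyde | COCOc1c(CC=C(C)C)cc(C=O)cc1CC=C(C)C
F4 | step 3 | (E)-1-[2-hydroxy-4-(oxan-2-yloxy)phenyl]-3-[4-(methoxymethoxy)-3,5-bis(3-methylbut-2-en-1-yl)phenyl]prop-2-en-1-one | COCOc1c(CC=C(C)C)cc(/C=C/C(=O)c2ccc(OC3CCCCO3)cc2O)cc1CC=C(C)C
F0 | step 2 | none | none
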